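## Retrosynthetic overview

1. The target is 14-deoxyandrographolide with one extra equatorial (7R) hydroxyl. The C7–O bond is traced back to the 8(17)-en-7-one (1,2-reduction), and the ketone to the allylic C7–H of the exocyclic alkene (allylic oxidation).
2. The butenolide is traced back to the alkylidene lactone of andrographolide by an SN2′ hydride displacement of the C14 oxygen, which moves the alkene into the lactone ring.
3. No ring is formed. Ring A, ring B and the lactone ring, together with C3, C4, C5, C9 and C10, are bought intact in andrographolide; only C7 is set in the route, in the last step.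

Assumption: andrographolide, a bulk commercial ent-labdane, counts as a commercially available starting material (compound 4 is sold only as a milligram reference standard, so it is made here).

## Route

**Step 1**
Reactants: 1 andrographolide
Product: 2 andrographolide triacetate (3,14,19-tri-O-acetylandrographolide)
Conditions: Ac2O (neat), 140 °C, 1 h
Reagents that add atoms: acetic anhydride, CC(=O)OC(C)=O
Why: Thermal O-acylation (nucleophilic acyl substitution) of all three hydroxyls without base, which avoids base-induced loss of the C14 acetate to the 11,12-diene; no stereocentre is touched.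

**Step 2**
Reactants: 2 andrographolide triacetate
Product: 4 butenolide diol (14-deoxyandrographolide), via butenolide diacetate 3 (not isolated)
Conditions: NaBH4 (0.6 equiv), THF/i-PrOH, −10 → 0 °C; then K2CO3, MeOH, 0 °C → rt
Reagents that add atoms: none
Why: Conjugate addition of hydride to C12 of the alkylidene lactone followed by E1cB loss of the C14 acetate (an SN2′ reduction) erases C14 and moves the alkene into the ring as the more stable butenolide, after which carbonate-catalysed transesterification frees O3 and O19 without touching any ring stereocentre.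

**Step 3**
Reactants: 4 butenolide diol
Product: 5 axial allylic alcohol ((7S)-7-hydroxy-14-deoxyandrographolide)
Conditions: SeO2 (0.5 equiv), t-BuOOH (70% aq., 3 equiv), CH2Cl2/1,4-dioxane, rt
Reagents that add atoms: tert-butyl hydroperoxide, CC(C)(C)OO (terminal oxygen donor; the oxygen is passed to C7 by the catalyst selenium dioxide, O=[Se]=O)
Why: Riley allylic oxidation, in which an ene reaction of the electron-rich C8=C17 alkene at C17 removes the axial H7 and a [2,3]-sigmatropic shift returns oxygen to C7 on the same axial face with the exocyclic alkene restored; the electron-poor butenolide alkene is inert, and the C7 configuration formed here is erased in step 4.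

**Step 4**
Reactants: 5 axial allylic alcohol
Product: 6 exocyclic enone (7-oxo-14-deoxyandrographolide)
Conditions: MnO2 (activated, 20 equiv), EtOAc, rt
Reagents that add atoms: none
Why: Chemoselective allylic alcohol oxidation, since MnO2 oxidises only the allylic C7 carbinol and leaves the saturated C3 and C19 hydroxyls, and the neutral heterogeneous conditions do not move the exocyclic alkene into the ring.

**Step 5**
Reactants: 6 exocyclic enone
Product: 7 target ((7R)-7-hydroxy-14-deoxyandrographolide)
Conditions: NaBH4, CeCl3·7H2O, MeOH, −78 °C
Reagents that add atoms: none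
Why: Luche reduction, in which CeCl3 enforces 1,2-addition and the small hydride attacks the trans-decalin ketone axially from the face of the axial H5 and H9, giving the equatorial 7R alcohol cis to the C10 methyl, while the butenolide is untouched at −78 °C.

## Compound list

1 | andrographolide | C=C1CC[C@@H]2[C@](C)(CO)[C@H](O)CC[C@@]2(C)[C@@H]1C/C=C1/C(=O)OC[C@H]1O | starting material
2 | andrographolide triacetate, 3,14,19-tri-O-acetylandrographolide (12E, 14S) | C=C1CC[C@@H]2[C@](C)(COC(C)=O)[C@H](OC(C)=O)CC[C@@]2(C)[C@@H]1C/C=C1/C(=O)OC[C@H]1OC(C)=O | intermediate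
3 | butenolide diacetate, 3,19-di-O-acetyl-14-deoxyandrographolide | C=C1CC[C@@H]2[C@](C)(COC(C)=O)[C@H](OC(C)=O)CC[C@@]2(C)[C@@H]1CCC1=CCOC1=O | intermediate (not isolated)
4 | butenolide diol, 14-deoxyandrographolide | C=C1CC[C@@H]2[C@](C)(CO)[C@H](O)CC[C@@]2(C)[C@@H]1CCC1=CCOC1=O | intermediate
5 | axial allylic alcohol, (7S)-7-hydroxy-14-deoxyandrographolide (7-OH axial, trans to the C10 methyl) | C=C1[C@@H](O)C[C@@H]2[C@](C)(CO)[C@H](O)CC[C@@]2(C)[C@@H]1CCC1=CCOC1=O | intermediate
6 | exocyclic enone, 7-oxo-14-deoxyandrographolide | C=C1C(=O)C[C@@H]2[C@](C)(CO)[C@H](O)CC[C@@]2(C)[C@@H]1CCC1=CCOC1=O | intermediate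
7 | (7R)-7-hydroxy-14-deoxyandrographolide (7-OH equatorial, cis to the C10 methyl) | C=C1[C@H](O)C[C@@H]2[C@](C)(CO)[C@H](O)CC[C@@]2(C)[C@@H]1CCC1=CCOC1=O | target

## Totals and risks

Total step count: 5. Longest linear sequence: 5 steps (1 → 7).

**Risk 1, step 2.** The borohydride may over-reduce the new butenolide, base may eliminate the C14 acetate to the 11,12-diene, and methanolysis of the hindered C3 acetate may be slow. The fallback sets out from 1 and comes back at 4.
- Compound 1 is treated with 2,2-dimethoxypropane and pyridinium p-toluenesulfonate in acetone to give the acetonide 3,19-O-isopropylideneandrographolide F1.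
- F1 reacts with 2-nitrobenzenesulfonylhydrazide, PPh3 and diethyl azodicarboxylate in THF at −30 °C; Mitsunobu displacement with inversion at C14 gives the allylic sulfonylhydrazide F2.
- On warming to 23 °C, F2 loses 2-nitrobenzenesulfinic acid to give the allylic diazene F3.
- F3 expels N2 in a retro-ene shift that puts hydrogen on C12 and the alkene at C13=C14, giving the 14-deoxy acetonide F4. This is a Myers reductive allylic transposition and uses neither hydride nor base.
- AcOH/H2O (7:3) at rt removes the acetonide and gives 4.

**Risk 2, step 3.** The free 1,3-diol may bind selenium, and oxidation may be slow or stray to C9. The fallback sets out from 3 and comes back at 6.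
- Compound 3 is isolated by stopping step 2 before the K2CO3 stage.
- Kharasch–Sosnovsky acyloxylation (CuBr 10 mol %, tert-butyl perbenzoate, MeCN, 60 °C) abstracts an allylic hydrogen at C7 and forms the C–O bond by copper-mediated transfer of benzoate, with the exocyclic alkene kept. This gives the allylic benzoate F5 as a mixture of C7 epimers.
- K2CO3 in MeOH cleaves the benzoate and both acetates to a mixture of 5 and 7.
- The mixture is oxidised without separation by MnO2, as in step 4, to 6.

**Risk 3, step 5.** The hydride may attack the wrong face, add 1,4 to the exocyclic enone, or reduce the butenolide. The fallback sets out from 6 and comes back at 7.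
- Substrate control is replaced by enzyme control: 6 is reduced by an NADPH-dependent ketoreductase chosen from a screening panel, with glucose and glucose dehydrogenase for cofactor recycling, in pH 7 phosphate buffer with 10% DMSO at 30 °C.
- The enzyme is selected by HPLC against authentic 5 and 7 for delivery of hydride to the C7 face that bears H5 and H9.
- No hydride reagent meets the butenolide, and the fallback makes no new compound (F0).

## Further compounds

F1 | step 2 | 3,19-O-isopropylideneandrographolide | C=C1CC[C@@H]2[C@](C)(CO3)[C@H](OC3(C)C)CC[C@@]2(C)[C@@H]1C/C=C1/C(=O)OC[C@H]1O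
F2 | step 2 | allylic sulfonylhydrazide, (14R)-14-deoxy-14-[1-(2-nitrobenzenesulfonyl)hydrazin-1-yl]-3,19-O-isopropylideneandrographolide | C=C1CC[C@@H]2[C@](C)(CO3)[C@H](OC3(C)C)CC[C@@]2(C)[C@@H]1C/C=C1/C(=O)OC[C@@H]1N(N)S(=O)(=O)c1ccccc1[N+](=O)[O-]
F3 | step 2 | allylic diazene, (14R)-14-deoxy-14-diazenyl-3,19-O-isopropylideneandrographolide | C=C1CC[C@@H]2[C@](C)(CO3)[C@H](OC3(C)C)CC[C@@]2(C)[C@@H]1C/C=C1/C(=O)OC[C@@H]1N=N
F4 | step 2 | 3,19-O-isopropylidene-14-deoxyandrographolide | C=C1CC[C@@H]2[C@](C)(CO3)[C@H](OC3(C)C)CC[C@@]2(C)[C@@H]1CCC1=CCOC1=O
F5 | step 3 | 3,19-di-O-acetyl-7-benzoyloxy-14-deoxyandrographolide (mixture of C7 epimers) | C=C1C(OC(=O)c3ccccc3)C[C@@H]2[C@](C)(COC(C)=O)[C@H](OC(C)=O)CC[C@@]2(C)[C@@H]1CCC1=CCOC1=O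
F0 | step 5 | none | none
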